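**Plan**

- Locants: ring O1, C2(=O), C3=C4, C5, C6; side chain C1'–C15' with hydroxyls on C2', C4' and C6'.
- Cuts, in retrosynthetic order: ring C3=C4 (metathesis) and O1–C6 (acrylate brought in with inversion at C6); the C2' carbinol back to a ketone; then C3'–C4' (aldol), giving methyl ketone 13 (C4–C6, C1'–C3') and aldehyde 6 (C4'–C15'); each fragment goes back to an allylation of an aldehyde.
- Enabling feature: the skipped oxygens. C4'–O is β to C2', and C2' is β to ring carbon C6, which carries ring oxygen O1. With C2' as a ketone and C6–O as a PMB ether this is a β-alkoxy methyl ketone, whose boron enolate adds to aldehydes with 1,5-anti induction.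
- Forward: two allylborations with the same reagent make the fragments; the boron aldol joins the chain and sets C4'; directed reduction sets C2'; acetonide; PMB removal; Mitsunobu acrylation inverts C6; metathesis closes the only ring (the dihydropyranone) last; deprotection.
- Stereochemistry: C6' and a deliberately epimeric C6 from reagent-controlled allylboration; C4' from the C6 ether (1,5-anti, reinforced by C6'); C2' from C4' (1,3-anti hydride delivery); natural C6 by SN2 inversion.

Key step: step 8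

Remark: (+)-B-allyldiisopinocampheylborane, the enantiomer made from (−)-α-pinene, is taken as the purchased 1 M pentane solution.

**Route**

Step 1
Reactants: 1 decanal
Product: 3 (S)-tridec-1-en-4-ol, via diisopinocampheylborinate ester 2 (not isolated)
Conditions: (+)-Ipc2B(allyl) (1 M in pentane), Et2O, −78 °C; then 3 M NaOH, 30% H2O2, 0 °C to rt
Reagents that add atoms: (+)-B-allyldiisopinocampheylborane, C=CCB([C@H]1C[C@H]2C[C@@H]([C@@H]1C)C2(C)C)[C@H]1C[C@H]2C[C@@H]([C@@H]1C)C2(C)C
Why: Brown asymmetric allylboration, in which the allyl group is delivered through a chair six-membered transition state to the Re face of the aldehyde under control of the isopinocampheyl groups, which should set the carbinol as S; alkaline peroxide then cleaves borinate 2.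

Step 2
Reactants: 3 (S)-tridec-1-en-4-ol
Product: 4 (S)-tert-butyldimethyl(tridec-1-en-4-yloxy)silane
Conditions: TBSCl, imidazole, DMF, rt
Reagents that add atoms: tert-butyldimethylsilyl chloride, CC(C)(C)[Si](C)(C)Cl
Why: Standard silylation of a secondary alcohol; a silyl ether is chosen here so that it stays orthogonal to the PMB ether of the ketone fragment.

Step 3
Reactants: 4 (S)-tert-butyldimethyl(tridec-1-en-4-yloxy)silane
Product: 6 (S)-3-[(tert-butyldimethylsilyl)oxy]dodecanal, via secondary ozonide 5 (not isolated)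
Conditions: O3, CH2Cl2, −78 °C; then PPh3, −78 °C to rt
Reagents that add atoms: ozone, [O-][O+]=O
Why: Ozonolysis of the terminal alkene with reductive work-up gives the aldehyde one carbon shorter under neutral conditions that leave the β-silyloxy centre untouched.

Step 4
Reactants: 7 ethyl 2-(2-methyl-1,3-dioxolan-2-yl)acetate
Product: 9 2-(2-methyl-1,3-dioxolan-2-yl)acetaldehyde, via aluminium hemiacetal 8 (not isolated)
Conditions: i-Bu2AlH (1.05 equiv), CH2Cl2, −78 °C; then MeOH, aq. potassium sodium tartrate (KNaC4H4O6)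
Reagents that add atoms: none
Why: Partial reduction of an ester, in which the tetrahedral aluminium hemiacetal 8 (held by chelation to a dioxolane oxygen) persists at −78 °C and collapses to the aldehyde only on work-up.

Step 5
Reactants: 9 2-(2-methyl-1,3-dioxolan-2-yl)acetaldehyde
Product: 11 (R)-1-(2-methyl-1,3-dioxolan-2-yl)pent-4-en-2-ol, via diisopinocampheylborinate ester 10 (not isolated)
Conditions: (+)-Ipc2B(allyl) (1 M in pentane), Et2O, −78 °C; then 3 M NaOH, 30% H2O2, 0 °C to rt
Reagents that add atoms: (+)-B-allyldiisopinocampheylborane, C=CCB([C@H]1C[C@H]2C[C@@H]([C@@H]1C)C2(C)C)[C@H]1C[C@H]2C[C@@H]([C@@H]1C)C2(C)C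
Why: Brown allylboration with the same reagent and the same Re-face attack as in step 1 (the descriptor is R only because the ketal-bearing arm outranks allyl); this centre is deliberately epimeric to C6 of the target.

Step 6
Reactants: 11 (R)-1-(2-methyl-1,3-dioxolan-2-yl)pent-4-en-2-ol
Product: 12 2-[(2R)-2-[(4-methoxybenzyl)oxy]pent-4-en-1-yl]-2-methyl-1,3-dioxolane
Conditions: NaH, PMBCl, Bu4NI (cat.), THF/DMF, 0 °C to rt
Reagents that add atoms: 4-methoxybenzyl chloride, COc1ccc(CCl)cc1
Why: Williamson etherification of the sodium alkoxide under iodide catalysis; a benzyl-type β-ether is what the later boron aldol needs for 1,5-induction.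

Step 7
Reactants: 12 2-[(2R)-2-[(4-methoxybenzyl)oxy]pent-4-en-1-yl]-2-methyl-1,3-dioxolane
Product: 13 (R)-4-[(4-methoxybenzyl)oxy]hept-6-en-2-one
Conditions: PPTS, acetone/H2O, 50 °C
Reagents that add atoms: water, O
Why: Mild acid-catalysed hydrolysis of the dioxolane unmasks the methyl ketone, and PPTS is weak enough to spare the PMB ether and to avoid β-elimination of the alkoxy group.

Step 8
Reactants: 13 (R)-4-[(4-methoxybenzyl)oxy]hept-6-en-2-one; 6 (S)-3-[(tert-butyldimethylsilyl)oxy]dodecanal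
Product: 16 (4R,8R,10S)-10-[(tert-butyldimethylsilyl)oxy]-8-hydroxy-4-[(4-methoxybenzyl)oxy]nonadec-1-en-6-one, via dibutylboron enolate 14 (not isolated), via dibutylboron aldolate 15 (not isolated)
Conditions: Bu2BOTf, i-Pr2NEt, Et2O, −78 °C; then 6, −78 °C; then pH 7 buffer, MeOH, 30% H2O2, 0 °C
Reagents that add atoms: none
Why: Bu2BOTf and i-Pr2NEt enolise 13 kinetically on the methyl side to enolate 14, which adds to 6 through a closed six-membered boron transition state in boat form, where the formyl C–H of the bound aldehyde hydrogen-bonds to the PMB ether oxygen and so exposes one enolate face. The closest known reaction type is the 1,5-anti boron aldol of β-alkoxy methyl ketones. No ring is closed. The one new stereocentre, C8 of 16 (C4' of the target), should be set R by the C4 p-methoxybenzyloxy centre of the enolate (1,5-anti), and the weak 1,3-anti preference of the β-silyloxy aldehyde points the same way, so the pair is matched. The step needs regioselective enolisation (CH3 and not CH2, where loss of the β-alkoxide would follow) and enolate-face selectivity; the first is secured by the dialkylboron triflate with a hindered amine at −78 °C, the second by the benzyl-type (not silyl) ether in 13. Buffered peroxide work-up frees 16 from aldolate 15 without retro-aldol.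

Step 9
Reactants: 16 (4R,8R,10S)-10-[(tert-butyldimethylsilyl)oxy]-8-hydroxy-4-[(4-methoxybenzyl)oxy]nonadec-1-en-6-one
Product: 18 (4R,6S,8S,10S)-10-[(tert-butyldimethylsilyl)oxy]-4-[(4-methoxybenzyl)oxy]nonadec-1-ene-6,8-diol, via alkoxydiacetoxyborohydride 17 (not isolated)
Conditions: Me4NBH(OAc)3, MeCN/AcOH (1:1), −30 °C
Reagents that add atoms: none
Why: Evans–Saksena reduction, in which the C8 hydroxyl exchanges an acetate on boron to give 17 and hydride is then delivered intramolecularly to the acid-activated C6 ketone through a chair transition state, so the new carbinol should be 1,3-anti to C8.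

Step 10
Reactants: 18 (4R,6S,8S,10S)-10-[(tert-butyldimethylsilyl)oxy]-4-[(4-methoxybenzyl)oxy]nonadec-1-ene-6,8-diol
Product: 19 tert-butyl({(2S)-1-[(4S,6R)-6-{(2R)-2-[(4-methoxybenzyl)oxy]pent-4-en-1-yl}-2,2-dimethyl-1,3-dioxan-4-yl]undecan-2-yl}oxy)dimethylsilane (anti-acetonide)
Conditions: 2,2-dimethoxypropane, PPTS (cat.), CH2Cl2, rt
Reagents that add atoms: 2,2-dimethoxypropane, COC(C)(C)OC
Why: Acid-catalysed acetal exchange masks both hydroxyls of the 1,3-diol in one step, and the acetonide should also allow the anti relationship to be checked by 13C NMR of the acetal carbons.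

Step 11
Reactants: 19 anti-acetonide PMB ether
Product: 20 (2R)-1-[(4R,6S)-6-{(2S)-2-[(tert-butyldimethylsilyl)oxy]undecyl}-2,2-dimethyl-1,3-dioxan-4-yl]pent-4-en-2-ol
Conditions: DDQ, CH2Cl2/pH 7 buffer (10:1), 0 °C
Reagents that add atoms: none
Why: Oxidative cleavage of the electron-rich p-methoxybenzyl ether by DDQ (benzylic hydride abstraction, then hydrolysis) frees only this hydroxyl, while silyl ether, acetonide and terminal alkene are inert under buffered conditions.

Step 12
Reactants: 20 (2R)-1-[(4R,6S)-6-{(2S)-2-[(tert-butyldimethylsilyl)oxy]undecyl}-2,2-dimethyl-1,3-dioxan-4-yl]pent-4-en-2-ol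
Product: 22 (2S)-1-[(4S,6S)-6-{(2S)-2-[(tert-butyldimethylsilyl)oxy]undecyl}-2,2-dimethyl-1,3-dioxan-4-yl]pent-4-en-2-yl prop-2-enoate, via alkoxyphosphonium acrylate 21 (not isolated)
Conditions: acrylic acid, PPh3, DIAD, THF, 0 °C to rt
Reagents that add atoms: acrylic acid, C=CC(=O)O
Why: Mitsunobu esterification, in which PPh3 and DIAD activate the hydroxyl as alkoxyphosphonium 21 and acrylate displaces it by SN2 with inversion, turning the provisional centre into the configuration required at C6 of the lactone and installing the acryloyl group in the same operation.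

Step 13
Reactants: 22 (2S)-1-[(4S,6S)-6-{(2S)-2-[(tert-butyldimethylsilyl)oxy]undecyl}-2,2-dimethyl-1,3-dioxan-4-yl]pent-4-en-2-yl prop-2-enoate
Product: 23 (6S)-6-{[(4S,6S)-6-{(2S)-2-[(tert-butyldimethylsilyl)oxy]undecyl}-2,2-dimethyl-1,3-dioxan-4-yl]methyl}-5,6-dihydro-2H-pyran-2-one
Conditions: second-generation Grubbs catalyst, RuCl2(=CHPh)(PCy3)(H2IMes) (5 mol %), CH2Cl2 (0.005 M), 40 °C
Reagents that add atoms: none
Why: Ring-closing olefin metathesis between the acrylate and the terminal alkene closes the six-membered α,β-unsaturated lactone (the ring alkene is necessarily Z), driven by loss of ethene.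

Step 14
Reactants: 23 (6S)-6-{[(4S,6S)-6-{(2S)-2-[(tert-butyldimethylsilyl)oxy]undecyl}-2,2-dimethyl-1,3-dioxan-4-yl]methyl}-5,6-dihydro-2H-pyran-2-one
Product: 24 (6S)-6-[(2S,4R,6S)-2,4,6-trihydroxypentadecyl]-5,6-dihydro-2H-pyran-2-one
Conditions: aq. HF (48%), MeCN, 0 °C to rt
Reagents that add atoms: none
Why: Aqueous HF in acetonitrile cleaves the secondary TBS ether and hydrolyses the strained anti (twist-boat) acetonide in one operation, under conditions that should leave the unsaturated lactone and all four stereocentres intact.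

**Compound list**

1 | decanal | CCCCCCCCCC=O | starting material
2 | (S)-tridec-1-en-4-yl diisopinocampheylborinate | CCCCCCCCC[C@H](OB([C@H]1C[C@H]2C[C@@H]([C@@H]1C)C2(C)C)[C@H]1C[C@H]2C[C@@H]([C@@H]1C)C2(C)C)CC=C | intermediate
3 | (S)-tridec-1-en-4-ol | CCCCCCCCC[C@H](O)CC=C | intermediate
4 | (S)-tert-butyldimethyl(tridec-1-en-4-yloxy)silane | CCCCCCCCC[C@H](O[Si](C)(C)C(C)(C)C)CC=C | intermediate
5 | 3-{(2S)-2-[(tert-butyldimethylsilyl)oxy]undecyl}-1,2,4-trioxolane (secondary ozonide) | CCCCCCCCC[C@H](O[Si](C)(C)C(C)(C)C)CC1OCOO1 | intermediate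
6 | (S)-3-[(tert-butyldimethylsilyl)oxy]dodecanal | CCCCCCCCC[C@H](O[Si](C)(C)C(C)(C)C)CC=O | intermediate
7 | ethyl 2-(2-methyl-1,3-dioxolan-2-yl)acetate | CCOC(=O)CC1(C)OCCO1 | starting material
8 | [1-ethoxy-2-(2-methyl-1,3-dioxolan-2-yl)ethoxy]bis(2-methylpropyl)alumane (aluminium hemiacetal) | CCOC(CC1(C)OCCO1)O[Al](CC(C)C)CC(C)C | intermediate
9 | 2-(2-methyl-1,3-dioxolan-2-yl)acetaldehyde | O=CCC1(C)OCCO1 | intermediate
10 | (R)-1-(2-methyl-1,3-dioxolan-2-yl)pent-4-en-2-yl diisopinocampheylborinate | CC1(C[C@H](OB([C@H]2C[C@H]3C[C@@H]([C@@H]2C)C3(C)C)[C@H]2C[C@H]3C[C@@H]([C@@H]2C)C3(C)C)CC=C)OCCO1 | intermediate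
11 | (R)-1-(2-methyl-1,3-dioxolan-2-yl)pent-4-en-2-ol | CC1(C[C@H](O)CC=C)OCCO1 | intermediate
12 | 2-[(2R)-2-[(4-methoxybenzyl)oxy]pent-4-en-1-yl]-2-methyl-1,3-dioxolane | CC1(C[C@H](OCc2ccc(OC)cc2)CC=C)OCCO1 | intermediate
13 | (R)-4-[(4-methoxybenzyl)oxy]hept-6-en-2-one | CC(=O)C[C@H](OCc1ccc(OC)cc1)CC=C | intermediate
14 | dibutyl{[(4R)-4-[(4-methoxybenzyl)oxy]hepta-1,6-dien-2-yl]oxy}borane (boron enolate of 13) | C=C(OB(CCCC)CCCC)C[C@H](OCc1ccc(OC)cc1)CC=C | intermediate
15 | dibutylborinate of the C8 hydroxyl of 16 (boron aldolate) | CCCCCCCCC[C@H](O[Si](C)(C)C(C)(C)C)C[C@@H](OB(CCCC)CCCC)CC(=O)C[C@H](OCc1ccc(OC)cc1)CC=C | intermediate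
16 | (4R,8R,10S)-10-[(tert-butyldimethylsilyl)oxy]-8-hydroxy-4-[(4-methoxybenzyl)oxy]nonadec-1-en-6-one | CCCCCCCCC[C@H](O[Si](C)(C)C(C)(C)C)C[C@@H](O)CC(=O)C[C@H](OCc1ccc(OC)cc1)CC=C | intermediate
17 | tetramethylammonium diacetoxy(hydrido)borate ester of the C8 hydroxyl of 16 | CCCCCCCCC[C@H](O[Si](C)(C)C(C)(C)C)C[C@@H](O[BH-](OC(C)=O)OC(C)=O)CC(=O)C[C@H](OCc1ccc(OC)cc1)CC=C.C[N+](C)(C)C | intermediate
18 | (4R,6S,8S,10S)-10-[(tert-butyldimethylsilyl)oxy]-4-[(4-methoxybenzyl)oxy]nonadec-1-ene-6,8-diol | CCCCCCCCC[C@H](O[Si](C)(C)C(C)(C)C)C[C@@H](O)C[C@H](O)C[C@H](OCc1ccc(OC)cc1)CC=C | intermediate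
19 | tert-butyl({(2S)-1-[(4S,6R)-6-{(2R)-2-[(4-methoxybenzyl)oxy]pent-4-en-1-yl}-2,2-dimethyl-1,3-dioxan-4-yl]undecan-2-yl}oxy)dimethylsilane | CCCCCCCCC[C@H](O[Si](C)(C)C(C)(C)C)C[C@@H]1C[C@@H](C[C@H](OCc2ccc(OC)cc2)CC=C)OC(C)(C)O1 | intermediate
20 | (2R)-1-[(4R,6S)-6-{(2S)-2-[(tert-butyldimethylsilyl)oxy]undecyl}-2,2-dimethyl-1,3-dioxan-4-yl]pent-4-en-2-ol | CCCCCCCCC[C@H](O[Si](C)(C)C(C)(C)C)C[C@@H]1C[C@@H](C[C@H](O)CC=C)OC(C)(C)O1 | intermediate
21 | alkoxytriphenylphosphonium acrylate formed from 20 (P–O on the pentenyl C2, configuration retained) | CCCCCCCCC[C@H](O[Si](C)(C)C(C)(C)C)C[C@@H]1C[C@@H](C[C@H](O[P+](c2ccccc2)(c2ccccc2)c2ccccc2)CC=C)OC(C)(C)O1.C=CC(=O)[O-] | intermediate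
22 | (2S)-1-[(4S,6S)-6-{(2S)-2-[(tert-butyldimethylsilyl)oxy]undecyl}-2,2-dimethyl-1,3-dioxan-4-yl]pent-4-en-2-yl prop-2-enoate | CCCCCCCCC[C@H](O[Si](C)(C)C(C)(C)C)C[C@@H]1C[C@@H](C[C@@H](OC(=O)C=C)CC=C)OC(C)(C)O1 | intermediate
23 | (6S)-6-{[(4S,6S)-6-{(2S)-2-[(tert-butyldimethylsilyl)oxy]undecyl}-2,2-dimethyl-1,3-dioxan-4-yl]methyl}-5,6-dihydro-2H-pyran-2-one | CCCCCCCCC[C@H](O[Si](C)(C)C(C)(C)C)C[C@@H]1C[C@@H](C[C@@H]2CC=CC(=O)O2)OC(C)(C)O1 | intermediate
24 | (6S)-6-[(2S,4R,6S)-2,4,6-trihydroxypentadecyl]-5,6-dihydro-2H-pyran-2-one | CCCCCCCCC[C@H](O)C[C@@H](O)C[C@H](O)C[C@@H]1CC=CC(=O)O1 | target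

**Step count and risks**

Total: 14 steps. Longest linear sequence: 11 steps (7 to 24 through steps 4–14); the aldehyde branch (steps 1–3) joins at step 8.

Steps most likely to fail:

1. Step 8. The risk is erosion of enolate-face selectivity in the closed boron transition state, or loss of the β-alkoxy group by elimination during enolisation. The fallback sets out from 13 and moves the control to the aldehyde in an open transition state. Ketone 13 is deprotonated on the methyl side with LiN(SiMe3)2 and trapped with Me3SiCl (THF, −78 °C) to give trimethyl{[(4R)-4-[(4-methoxybenzyl)oxy]hepta-1,6-dien-2-yl]oxy}silane F1. A Mukaiyama aldol of this enol ether with 6 (BF3·OEt2, CH2Cl2, −78 °C) should then be steered 1,3-anti by the β-silyloxy centre of the aldehyde alone. That is the same diastereomer, so the fallback comes back to the route at 16.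

2. Step 12. The risk is elimination of the activated homoallylic alcohol to a diene, or slow displacement by the weakly acidic, polymerisable acrylic acid, leading to incomplete inversion. The fallback sets out from 20 and separates inversion from acylation. A Mitsunobu reaction with the more acidic 4-nitrobenzoic acid (PPh3, DIAD, toluene) should give (2S)-1-[(4S,6S)-6-{(2S)-2-[(tert-butyldimethylsilyl)oxy]undecyl}-2,2-dimethyl-1,3-dioxan-4-yl]pent-4-en-2-yl 4-nitrobenzoate F2. Methanolysis (K2CO3, MeOH) gives the inverted alcohol (2S)-1-[(4R,6S)-6-{(2S)-2-[(tert-butyldimethylsilyl)oxy]undecyl}-2,2-dimethyl-1,3-dioxan-4-yl]pent-4-en-2-ol F3. O-Acylation with acryloyl chloride and i-Pr2NEt (CH2Cl2, 0 °C) proceeds with retention and comes back to the route at 22.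

3. Step 14. The risk is intramolecular oxa-Michael addition of the freed C2' hydroxyl to C4 of the unsaturated lactone, or lactone opening, while acid is present. The fallback sets out from 22 and changes the order of events. Aqueous HF in MeCN removes the acetonide and the silyl ether first, giving (4S,6S,8R,10S)-6,8,10-trihydroxynonadec-1-en-4-yl prop-2-enoate F4. Ring-closing metathesis of this unprotected triol with the second-generation Grubbs catalyst (CH2Cl2, 40 °C) then forms the lactone under neutral conditions as the last step and comes back to the route at 24.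

Further compounds
F1 | step 8 | trimethyl{[(4R)-4-[(4-methoxybenzyl)oxy]hepta-1,6-dien-2-yl]oxy}silane | C=C(O[Si](C)(C)C)C[C@H](OCc1ccc(OC)cc1)CC=C
F2 | step 12 | (2S)-1-[(4S,6S)-6-{(2S)-2-[(tert-butyldimethylsilyl)oxy]undecyl}-2,2-dimethyl-1,3-dioxan-4-yl]pent-4-en-2-yl 4-nitrobenzoate | CCCCCCCCC[C@H](O[Si](C)(C)C(C)(C)C)C[C@@H]1C[C@@H](C[C@@H](OC(=O)c2ccc([N+](=O)[O-])cc2)CC=C)OC(C)(C)O1
F3 | step 12 | (2S)-1-[(4R,6S)-6-{(2S)-2-[(tert-butyldimethylsilyl)oxy]undecyl}-2,2-dimethyl-1,3-dioxan-4-yl]pent-4-en-2-ol | CCCCCCCCC[C@H](O[Si](C)(C)C(C)(C)C)C[C@@H]1C[C@@H](C[C@@H](O)CC=C)OC(C)(C)O1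
F4 | step 14 | (4S,6S,8R,10S)-6,8,10-trihydroxynonadec-1-en-4-yl prop-2-enoate | CCCCCCCCC[C@H](O)C[C@@H](O)C[C@H](O)C[C@@H](OC(=O)C=C)CC=C
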